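Decalin carbons carry drimane numbers (C4 = CMe2, C5 and C10 = ring fusion, C8 bears C12, C9 bears C11).
Cuts: the cinnamate at its Cα=Cβ alkene and at the acyl C–O bond; C9–C11 and C8–C12 back to a C9 ketone; ring A at C2–C3; last C4–C5 and C1–C10.
Enabling feature: in ring B the tertiary C5 (bonded to C4) and the quaternary C10 (bonded to C1 and a methyl) are neighbours and C10 adjoins C9, so C5, C10 and C9 are the β-carbon, α-carbon and carbonyl of 2-methylcyclohex-2-enone.
Forward: ring B is bought; one pot adds a ketene acetal at C5 and acrylate at C10; a Dieckmann condensation closes ring A and the spare ester and C3 oxygen are removed; C12 and C11 go onto C8 and C9; the aryl acrylate is attached last by acylation and olefination.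
Stereochemistry: C5 from a chiral counter-anion catalyst; C10 by addition anti to the C5 substituent (hence the trans fusion); C9 by kinetic protonation opposite the axial C10 methyl; the E alkene from the Horner–Wadsworth–Emmons step.

Key step: step 1

Assumption: the sense of induction of the imidodiphosphorimidate catalyst on this enone cannot be predicted, so the route is written for whichever antipode (both binaphthyl axes R or both S) delivers the (5S) configuration of the target.

Step 1
Reactants: 1 2-methylcyclohex-2-en-1-one; 2 dimethylketene methyl trimethylsilyl acetal; 3 methyl acrylate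
Product: 6 methyl 2-[(1R,2S)-2-(3-methoxy-3-oxopropyl)-2-methyl-3-oxocyclohexyl]-2-methylpropanoate, via silyl enol ether 4 (not isolated), via silyl ketene acetal 5 (not isolated)
Conditions: chiral imidodiphosphorimidate acid HN[P(=NSO2CF3)(O2C20H10Ar2)]2 (two 3,3'-diaryl-1,1'-binaphthalene-2,2'-diolate units, Ar = 3,5-(CF3)2C6H3; 3 mol%), toluene, −40 °C, 1 + 2 (1.0 equiv each); then 3 (1.1 equiv, slow addition), −40 to −20 °C; then 1 M aq. HCl, THF, 0 °C
Reagents that add atoms: none
Why: Proposed new method: the acid is silylated by 2 and the silylium–chiral-anion pair activates 1 at oxygen, 2 adds to C5 and silyl transfer leaves the regiodefined C9=C10 enol ether 4, which attacks O-silylated 3 through C10 and passes the silyl group to the new ester enolate (5); acidic work-up gives 6, and no ring closes. The closest known reactions are the counter-anion-directed catalytic asymmetric Mukaiyama–Michael addition of silyl ketene acetals to enones and enoates and the silylium-catalysed Michael addition of silyl enol ethers to acrylates; what is new is running both in one pot on an α-methyl enone. C5 is set by the chiral anion, which leaves one enone face open. C10 is set by the substrate: the tertiary ester group on C5 stands pseudoaxial beside the C10 methyl and shields its own face, so 3 enters anti and the two arms come out trans. The step needs one enone face, anti addition at C10 and a single addition of acrylate; the first two rest on the catalyst and on the bulk at C5, the third on adding 3 only after 2 is spent, near one equivalent and cold.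

Step 2
Reactants: 6 keto diester
Product: 7 methyl 3-[(6S,7R)-7-(1-methoxy-2-methyl-1-oxopropan-2-yl)-6-methyl-1,4-dioxaspiro[4.5]decan-6-yl]propanoate
Conditions: Me3SiOCH2CH2OSiMe3, Me3SiOTf (5 mol%), CH2Cl2, −78 to −20 °C; pyridine quench
Reagents that add atoms: 1,2-bis(trimethylsilyloxy)ethane, C[Si](C)(C)OCCO[Si](C)(C)C
Why: Silyl-transfer ketalisation (dioxolane formation) proceeds at low temperature on α-quaternary cyclohexanones, leaves the methyl esters alone and masks the only ketone before base is used.

Step 3
Reactants: 7 dioxolane diester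
Product: 8 methyl (4a'S,8a'S)-5',5',8a'-trimethyl-6'-oxooctahydro-2'H-spiro[1,3-dioxolane-2,1'-naphthalene]-7'-carboxylate (trans-fused; C3 ketone and C2 ester in drimane numbering; C2 epimers and enol)
Conditions: KOtBu (2.2 equiv), THF, 0 °C to reflux; then AcOH
Reagents that add atoms: none
Why: Dieckmann condensation: only the propanoate arm can enolise, its C2 enolate attacks the non-enolisable C3 ester held gauche on the neighbouring ring carbon (6-exo-trig), and deprotonation of the β-keto ester drives closure to the trans-fused ring A.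

Step 4
Reactants: 8 β-keto ester
Product: 9 (4a'S,8a'S)-5',5',8a'-trimethylhexahydro-2'H-spiro[1,3-dioxolane-2,1'-naphthalen]-6'(5'H)-one (C3 ketone, C9 dioxolane)
Conditions: LiCl, H2O, DMSO, 150 °C
Reagents that add atoms: none
Why: Krapcho dealkoxycarbonylation removes the C2 ester under neutral conditions that the dioxolane tolerates, and no stereocentre is α to the C3 ketone.

Step 5
Reactants: 9 ketal ketone
Product: 11 (4a'S,8a'S)-5',5',8a'-trimethyloctahydro-2'H-spiro[1,3-dioxolane-2,1'-naphthalene], via hydrazone 10 (not isolated)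
Conditions: N2H4·H2O, KOH, diethylene glycol, 130 °C, then distil to 200 °C
Reagents that add atoms: none
Why: Wolff–Kishner reduction removes the C3 carbonyl beside the gem-dimethyl group, as is routine for 4,4-dimethyl-3-keto terpenoids, and the basic medium cannot touch the dioxolane or the ring-fusion centres.

Step 6
Reactants: 11 ketal
Product: 12 (4aS,8aS)-5,5,8a-trimethyloctahydronaphthalen-1(2H)-one (trans-decalone, ketone at C9)
Conditions: 2 M aq. HCl, THF, 40 °C
Reagents that add atoms: water, O
Why: Acid-catalysed ketal hydrolysis returns the C9 ketone, and since only C8 can enolise the ring fusion is safe.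

Step 7
Reactants: 12 trans-decalone
Product: 13 (2R,4aS,8aS)-2,5,5,8a-tetramethyloctahydronaphthalen-1(2H)-one (equatorial 8-methyl epimer expected; either epimer serves)
Conditions: LiN(iPr)2, THF, −78 °C; MeI, −78 to 0 °C
Reagents that add atoms: iodomethane, CI
Why: Enolate alkylation: C10 is quaternary, so only the C8 enolate can form and methylation installs C12, the new C8 centre being erased in step 8.

Step 8
Reactants: 13 methyl ketone
Product: 14 (4aS,8aS)-2,5,5,8a-tetramethyl-3,4,4a,5,6,7,8,8a-octahydronaphthalen-1-yl trifluoromethanesulfonate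
Conditions: KN(SiMe3)2, THF, −78 to 0 °C; PhN(SO2CF3)2, 0 °C to rt
Reagents that add atoms: N-phenylbis(trifluoromethanesulfonimide), O=S(=O)(N(c1ccccc1)S(=O)(=O)C(F)(F)F)C(F)(F)F
Why: Enol triflate formation: the only possible enolate of 13 is O-sulfonylated, giving the tetrasubstituted C8=C9 triflate regiospecifically.

Step 9
Reactants: 14 enol triflate
Product: 15 methyl (4aS,8aS)-2,5,5,8a-tetramethyl-3,4,4a,5,6,7,8,8a-octahydronaphthalene-1-carboxylate (methyl drim-8-en-11-oate)
Conditions: Pd(OAc)2 (5 mol%), Ph2P(CH2)3PPh2, CO (1 atm), MeOH, Et3N, DMF, 70 °C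
Reagents that add atoms: carbon monoxide, [C-]#[O+]; methanol, CO
Why: Palladium-catalysed alkoxycarbonylation of an enol triflate (oxidative addition of zerovalent palladium, CO insertion, methanolysis) introduces C11, as is done for 2,6,6-trimethylcyclohexenyl triflates.

Step 10
Reactants: 15 conjugated ester
Product: 16 methyl (1S,4aS,8aS)-5,5,8a-trimethyl-2-methylidenedecahydronaphthalene-1-carboxylate (methyl albicanate)
Conditions: LiN(iPr)2, THF, −78 to −30 °C; then AcOH, −78 °C
Reagents that add atoms: none
Why: Deconjugative protonation of a dienolate: the carbonyl-bound lithium amide removes a proton from the C12 methyl, the γ-carbon cis to the ester, and kinetic α-protonation on the face opposite the axial C10 methyl gives the 8(12)-alkene with the equatorial (9S) ester.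

Step 11
Reactants: 16 methyl albicanate
Product: 17 [(1S,4aS,8aS)-5,5,8a-trimethyl-2-methylidenedecahydronaphthalen-1-yl]methanol (albicanol)
Conditions: LiAlH4, Et2O, 0 °C; aq. potassium sodium tartrate
Reagents that add atoms: none
Why: Hydride reduction of the ester to the primary alcohol is faster than enolisation, so neither the exocyclic alkene nor C9 should move.

Step 12
Reactants: 17 albicanol
Product: 18 albicanyl (diethoxyphosphoryl)acetate
Conditions: (EtO)2P(O)CH2CO2H, N,N'-dicyclohexylcarbodiimide, 4-(dimethylamino)pyridine (cat.), CH2Cl2, 0 °C to rt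
Reagents that add atoms: (diethoxyphosphoryl)acetic acid, CCOP(=O)(CC(=O)O)OCC
Why: Steglich esterification acylates the hindered primary alcohol under neutral conditions that leave the acid-sensitive exocyclic alkene alone.

Step 13
Reactants: 19 2,4-dihydroxybenzaldehyde
Product: 20 2,4-bis(tert-butyldimethylsilyloxy)benzaldehyde
Conditions: tBuMe2SiCl (2.3 equiv), imidazole, DMF, rt
Reagents that add atoms: tert-butyldimethylsilyl chloride, CC(C)(C)[Si](C)(C)Cl
Why: Silylation of both phenols prevents phenoxide formation and coumarin-type lactonisation later, and the silyl ethers can be removed with fluoride without acid.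

Step 14
Reactants: 18 albicanyl phosphonoacetate; 20 bis-silylated aldehyde
Product: 21 albicanyl (E)-3-[2,4-bis(tert-butyldimethylsilyloxy)phenyl]prop-2-enoate
Conditions: LiCl, iPr2NEt, MeCN, rt
Reagents that add atoms: none
Why: Horner–Wadsworth–Emmons olefination under mild LiCl/amine conditions gives the E-cinnamate with an aromatic aldehyde and spares the aryl silyl ethers and the ester.

Step 15
Reactants: 21 bis-silyl ether
Product: 22 albicanyl (E)-3-(2,4-dihydroxyphenyl)prop-2-enoate (target)
Conditions: Bu4NF, AcOH, THF, 0 °C, exclusion of light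
Reagents that add atoms: none
Why: Fluoride cleavage of the aryl silyl ethers, buffered with acetic acid and run cold in the dark, should free both phenols without ester cleavage, E to Z isomerisation or alkene migration.

Compound list
1 | 2-methylcyclohex-2-en-1-one | CC1=CCCCC1=O | starting material
2 | dimethylketene methyl trimethylsilyl acetal (1-methoxy-2-methyl-1-(trimethylsilyloxy)prop-1-ene) | COC(O[Si](C)(C)C)=C(C)C | starting material
3 | methyl acrylate | C=CC(=O)OC | starting material
4 | methyl 2-methyl-2-[(1R)-2-methyl-3-(trimethylsilyloxy)cyclohex-2-en-1-yl]propanoate | COC(=O)C(C)(C)[C@@H]1CCCC(O[Si](C)(C)C)=C1C | intermediate (not isolated)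
5 | methyl 2-[(1R,2S)-2-[3-methoxy-3-(trimethylsilyloxy)prop-2-en-1-yl]-2-methyl-3-oxocyclohexyl]-2-methylpropanoate | O=C1CCC[C@@H](C(C)(C)C(=O)OC)[C@]1(C)CC=C(OC)O[Si](C)(C)C | intermediate (not isolated)
6 | methyl 2-[(1R,2S)-2-(3-methoxy-3-oxopropyl)-2-methyl-3-oxocyclohexyl]-2-methylpropanoate | O=C1CCC[C@@H](C(C)(C)C(=O)OC)[C@]1(C)CCC(=O)OC | intermediate
7 | methyl 3-[(6S,7R)-7-(1-methoxy-2-methyl-1-oxopropan-2-yl)-6-methyl-1,4-dioxaspiro[4.5]decan-6-yl]propanoate | COC(=O)CC[C@@]1(C)[C@H](C(C)(C)C(=O)OC)CCCC12OCCO2 | intermediate
8 | methyl (4a'S,8a'S)-5',5',8a'-trimethyl-6'-oxooctahydro-2'H-spiro[1,3-dioxolane-2,1'-naphthalene]-7'-carboxylate | O1CCOC12CCC[C@H]3C(C)(C)C(=O)C(C(=O)OC)C[C@]23C | intermediate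
9 | (4a'S,8a'S)-5',5',8a'-trimethylhexahydro-2'H-spiro[1,3-dioxolane-2,1'-naphthalen]-6'(5'H)-one | O1CCOC12CCC[C@H]3C(C)(C)C(=O)CC[C@]23C | intermediate
10 | hydrazone of 9 at the C3 carbonyl | O1CCOC12CCC[C@H]3C(C)(C)C(=NN)CC[C@]23C | intermediate (not isolated)
11 | (4a'S,8a'S)-5',5',8a'-trimethyloctahydro-2'H-spiro[1,3-dioxolane-2,1'-naphthalene] | O1CCOC12CCC[C@H]3C(C)(C)CCC[C@]23C | intermediate
12 | (4aS,8aS)-5,5,8a-trimethyloctahydronaphthalen-1(2H)-one | O=C1CCC[C@H]2C(C)(C)CCC[C@]12C | intermediate
13 | (2R,4aS,8aS)-2,5,5,8a-tetramethyloctahydronaphthalen-1(2H)-one | O=C1[C@H](C)CC[C@H]2C(C)(C)CCC[C@]12C | intermediate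
14 | (4aS,8aS)-2,5,5,8a-tetramethyl-3,4,4a,5,6,7,8,8a-octahydronaphthalen-1-yl trifluoromethanesulfonate | CC1=C(OS(=O)(=O)C(F)(F)F)[C@@]2(C)CCCC(C)(C)[C@@H]2CC1 | intermediate
15 | methyl (4aS,8aS)-2,5,5,8a-tetramethyl-3,4,4a,5,6,7,8,8a-octahydronaphthalene-1-carboxylate | CC1=C(C(=O)OC)[C@@]2(C)CCCC(C)(C)[C@@H]2CC1 | intermediate
16 | methyl (1S,4aS,8aS)-5,5,8a-trimethyl-2-methylidenedecahydronaphthalene-1-carboxylate | C=C1CC[C@H]2C(C)(C)CCC[C@]2(C)[C@H]1C(=O)OC | intermediate
17 | [(1S,4aS,8aS)-5,5,8a-trimethyl-2-methylidenedecahydronaphthalen-1-yl]methanol (albicanol) | C=C1CC[C@H]2C(C)(C)CCC[C@]2(C)[C@H]1CO | intermediate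
18 | [(1S,4aS,8aS)-5,5,8a-trimethyl-2-methylidenedecahydronaphthalen-1-yl]methyl (diethoxyphosphoryl)acetate | C=C1CC[C@H]2C(C)(C)CCC[C@]2(C)[C@H]1COC(=O)CP(=O)(OCC)OCC | intermediate
19 | 2,4-dihydroxybenzaldehyde | O=Cc1ccc(O)cc1O | starting material
20 | 2,4-bis(tert-butyldimethylsilyloxy)benzaldehyde | O=Cc1ccc(O[Si](C)(C)C(C)(C)C)cc1O[Si](C)(C)C(C)(C)C | intermediate
21 | [(1S,4aS,8aS)-5,5,8a-trimethyl-2-methylidenedecahydronaphthalen-1-yl]methyl (E)-3-[2,4-bis(tert-butyldimethylsilyloxy)phenyl]prop-2-enoate | C=C1CC[C@H]2C(C)(C)CCC[C@]2(C)[C@H]1COC(=O)/C=C/c1ccc(O[Si](C)(C)C(C)(C)C)cc1O[Si](C)(C)C(C)(C)C | intermediate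
22 | [(1S,4aS,8aS)-5,5,8a-trimethyl-2-methylidenedecahydronaphthalen-1-yl]methyl (E)-3-(2,4-dihydroxyphenyl)prop-2-enoate | C=C1CC[C@H]2C(C)(C)CCC[C@]2(C)[C@H]1COC(=O)/C=C/c1ccc(O)cc1O | target

Total step count: 15. Longest linear sequence: 14 (steps 1 to 12, then 14 and 15; step 13 is the side branch).

Steps most likely to fail

Step 1. Three processes may defeat the one-pot coupling: chain growth, because the ketene acetal 5 formed in the second addition is a better nucleophile than enol ether 4 and may add to further acrylate; weak facial discrimination of the α-methyl enone by the chiral anion; and slow bond formation at the congested C10. The fallback makes the two bonds separately by known reactions, sets out from 2 and returns at 6. Ketene acetal 2 is added to purchased cyclohex-2-en-1-one under a chiral oxazaborolidinium triflimide Lewis acid (the B-(2-methylphenyl)oxazaborolidine of α,α-diphenylprolinol protonated by HN(SO2CF3)2, with Ph3PO, toluene, −20 °C). This catalytic asymmetric Mukaiyama–Michael addition is established for this nucleophile and simple cyclic enones, and should give the silyl enol ether methyl 2-methyl-2-[(1R)-3-(trimethylsilyloxy)cyclohex-2-en-1-yl]propanoate F1. Regiospecific fluoride-mediated methylation (benzyltrimethylammonium fluoride, MeI, THF) would turn it into the ketone methyl 2-methyl-2-[(1R,2S)-2-methyl-3-oxocyclohexyl]propanoate F2. Condensation with (S)-1-phenylethylamine (toluene, azeotropic removal of water) would give the imine methyl 2-methyl-2-[(1R,2S)-2-methyl-3-{[(1S)-1-phenylethyl]imino}cyclohexyl]propanoate F3. Its more substituted secondary enamine tautomer adds to methyl acrylate 3 (THF, 40 °C) at C10, anti to the ring substituent and in the sense known for this auxiliary with 2-methylcyclohexanone imines. Aqueous acetic acid then releases 6.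

Step 10. Deprotonation may lose regiocontrol (ring C7–H instead of C12–H, leading to the endocyclic 7-ene), or γ-protonation may return the conjugated ester. The fallback sets out from 15 and returns at 16 by photochemical deconjugation (254 nm, hexane, catalytic 1,2-dimethylimidazole). The excited ester takes a hydrogen by 1,5-shift, and in the ring only the C12 methyl is held cis to the ester carbonyl, so only the exocyclic dienol can form. Base-catalysed ketonisation then protonates C9 on the face opposite the C10 methyl. No compound outside the list arises (entry F0).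

Step 9. Oxidative addition of zerovalent palladium into the tetrasubstituted triflate flanked by the quaternary C10 may be slow, so that triflate cleavage back to 13 or reduction takes over. The fallback sets out from 13 and returns at 15 without a transition metal. N2H4·H2O, Et3N, EtOH at reflux would give (2R,4aS,8aS)-2,5,5,8a-tetramethyloctahydronaphthalen-1(2H)-one hydrazone F4. Barton vinyl iodide synthesis (I2, 1,1,3,3-tetramethylguanidine, Et2O, 0 °C) would convert it into (4aS,8aS)-1-iodo-2,5,5,8a-tetramethyl-3,4,4a,5,6,7,8,8a-octahydronaphthalene F5. Iodine–lithium exchange (tBuLi, 2 equiv, THF, −78 °C) and trapping with methyl chloroformate would then give 15.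

Further compounds
F1 | step 1 | methyl 2-methyl-2-[(1R)-3-(trimethylsilyloxy)cyclohex-2-en-1-yl]propanoate | COC(=O)C(C)(C)[C@@H]1CCCC(O[Si](C)(C)C)=C1
F2 | step 1 | methyl 2-methyl-2-[(1R,2S)-2-methyl-3-oxocyclohexyl]propanoate | COC(=O)C(C)(C)[C@@H]1CCCC(=O)[C@H]1C
F3 | step 1 | methyl 2-methyl-2-[(1R,2S)-2-methyl-3-{[(1S)-1-phenylethyl]imino}cyclohexyl]propanoate | COC(=O)C(C)(C)[C@@H]1CCCC(=N[C@@H](C)c2ccccc2)[C@H]1C
F0 | step 10 | none | none
F4 | step 9 | (2R,4aS,8aS)-2,5,5,8a-tetramethyloctahydronaphthalen-1(2H)-one hydrazone | NN=C1[C@H](C)CC[C@H]2C(C)(C)CCC[C@]12C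
F5 | step 9 | (4aS,8aS)-1-iodo-2,5,5,8a-tetramethyl-3,4,4a,5,6,7,8,8a-octahydronaphthalene | CC1=C(I)[C@@]2(C)CCCC(C)(C)[C@@H]2CC1
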